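## Structural features

The target is a (2S)-flavanone. Ring C is a dihydropyranone (O1, C2, C3, C4) fused to ring A through C4a and C8a, and C2 carries ring B, a 4-hydroxyphenyl group. Ring A is fully substituted: 5-OH (hydrogen-bonded to the C4 carbonyl), 6-OMe, 7-OMe, 8-prenyl and the two fusion carbons. C2 is the only stereocentre, a benzylic ether carbon β to the ketone, with no neighbouring stereocentre to relay from. It is fragile: enolisation at C3 can expel O1 (retro-oxa-Michael opening to the 2'-hydroxychalcone), and a free 4'-phenoxide can push O1 out as well, so base erodes the configuration. The prenyl olefin is sensitive to strong acid and to electrophiles. The real difficulties are absolute control of this isolated, epimerisable C2 and the regiodefined placement of four different groups, one of them a C-prenyl group, on ring A. The key step uses the fact that O1–C8a–C4a–C4 is a latent ortho-quinone methide and C2–C3 with ring B is a latent styrene, so one [4+2] union makes O1–C2 and C3–C4 and closes ring C.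

## Logic of the disconnections

18 to 17: the O–acetyl bond at O4' is cut. The 4'-phenol must stay masked until the end because it would compete in the etherification at O5 and would labilise C2. The forward step must remove the ester without generating a phenoxide long enough to open ring C.

17 to 14: the C8–CH2 bond of the prenyl group is cut and traced back to an O5–prenyl ether. Both ortho positions of O5 (C6 and C4a) are blocked, so a Claisen shift followed by a Cope shift can only deliver the group to C8, the para position. This solves the regiochemistry of C-prenylation with no directing group. The forward step must run the two sigmatropic shifts without ionising the allyl ether.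

14 to 12 + 13: the O5–CH2 bond is cut. The forward etherification must alkylate a chelated, doubly flanked phenol at the primary carbon of 13 under conditions that do not enolise C3.

12 to 10: the O5–H is traced back to O5–CH3. The C4 carbonyl singles out the peri methyl ether by chelation, so the three methoxy groups can be carried as a uniform set from 1. The forward step needs a Lewis acid that stops after one demethylation and leaves the acetate alone.

10 to 9 to 8: the C4 carbonyl is traced back to a C4 methyl ether by way of the alcohol. The C4 stereocentre of 8 is sacrificial, so only C2 of 8 matters. The forward steps must exchange OMe for OH at a highly stabilised benzylic position and then oxidise without touching C2.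

8 to 3 + 4 + 5: O1–C2 and C3–C4 are cut together. This removes ring C and both stereocentres in one operation and leaves a salicylaldehyde, an orthoformate and a styrene. The forward step must control the face at C2 through a chiral counter-anion and must be run before the prenyl group is present, because an ortho-prenyl phenol would cyclise under the acid.

3 to 1: the C4a–CHO bond is cut. The two positions ortho to the hydroxyl of 1 are equivalent and the para position is blocked, so formylation has only one possible outcome.

## Other disconnections considered

Alternative 1: The cut is the C3=C4 bond of the enol form of the ketone. In the forward direction the diene A2, an (S)-1-arylallyl aryl ether carrying a 1-silyloxyvinyl group on C4a, would undergo ring-closing metathesis with the second-generation Grubbs catalyst (H2IMes)(PCy3)Cl2Ru=CHPh to give the 4-silyloxy-2H-chromene A1 with loss of ethylene.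
- In favour: C4 arrives at the ketone oxidation level, masked as an enol ether, so no hydrolysis and oxidation are needed. The C2 stereocentre is made earlier by established chemistry such as an asymmetric allylic etherification, so the stereochemistry does not rest on an untested catalytic step; on this point the alternative is better than the chosen plan. The prenyl group is present from the start, which avoids the etherification and rearrangement.
- Against: the prenyl olefin on C8 is a competent metathesis partner for the vinyl group and would close a seven-membered benzoxepine with loss of isobutene. The silyl enol ether is 1,1-disubstituted and twisted between two ortho substituents, so the desired closure is the slower one. Ruthenium hydride species could isomerise the allyl ether and destroy C2. Fluoride desilylation of A1 is basic enough to threaten C2. The hexasubstituted acetophenone needed for A2 takes several steps.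
- Comparison: on structure, this makes one ring bond where the chosen plan makes two bonds and the stereocentre together. On mechanism, metathesis is well understood but chemoselectivity against the prenyl group is the weak point, whereas the chosen plan introduces the prenyl group after all olefin-sensitive chemistry. On step economy, the sequence after ring closure is shorter, but the route to A2 is longer, and both plans need the same late 5-O-demethylation, so they are equal there.

Alternative 2: The cut is O1–C8a. The catechol A4, an (S)-β-hydroxy ketone, would be oxidised at a graphite anode (LiClO4, buffered aqueous acetonitrile) to the 3-acyl ortho-quinone, and the C2 hydroxyl would add to C8a. Rearomatisation would give the 5,6-dihydroxyflavanone A3.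
- In favour: C2 comes from a known asymmetric aldol or ketone reduction. C8a is the only unsubstituted quinone carbon and is activated by two carbonyl groups, so the regiochemistry is clear. The 5-OH is delivered free, so no Lewis-acid demethylation is needed, which is better than the chosen plan. The oxidant is the electrode and no strong acid is used.
- Against: A3 carries one more oxygen donor than A4 and should be easier to oxidise than its precursor, so over-oxidation has to be held back by charge control. Water in the medium competes with the hydroxyl for the quinone. The β-hydroxy ketone can dehydrate to the chalcone or undergo retro-aldol cleavage. The prenyl olefin sits on an electron-rich ring at the anode. A3 then needs a selective methylation of the 6-OH under conditions that do not open ring C, and the prenylated catechol for A4 is long to make.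
- Comparison: on structure, it forms one C–O bond of ring C and leaves the stereocentre to an earlier step. On mechanism, the stereochemical risk is lower than in the chosen plan, but the chemoselectivity risk is higher. On step economy, the end game (methylation, deacetylation) is shorter, but the overall count is expected to be higher because of the route to A4.

Alternative 3: The cut is C4–C4a. The acid chloride or trifluoroacetic mixed anhydride of the (S)-3-aryloxy-3-arylpropanoic acid A6 would acylate C4a under SnCl4 at low temperature to give the flavanone A5.
- In favour: C4a is the only free position on ring A and is activated by three oxygen donors, so the regiochemistry is certain. C4 is formed directly as the ketone. The prenyl group is already in place. Only 5-O-demethylation and deacetylation follow, the shortest end game of all four plans and better than the chosen plan on this count.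
- Against: a β-aryloxy acyl electrophile under a Lewis acid can lose the phenol by elimination to the cinnamoyl compound, or ionise the benzylic C2–O bond, and either path destroys C2. The prenyl olefin is exposed to SnCl4 and HCl. The hindered benzylic aryl ether stereocentre of A6 is itself hard to make in high purity, since etherification of a benzylic alcohol with inversion by a 2,6-flanked phenol tends to leak through ionisation. The 2-prenylphenol needed cannot be reached by a simple Claisen shift, which would give the reverse-prenyl isomer.
- Comparison: on structure, it makes one C–C bond and no stereocentre. On mechanism, the acylation is classical but runs through intermediates that endanger both C2 and the prenyl group, whereas the chosen plan creates C2 in the ring-forming step and keeps strong acid away from the prenyl group. On step economy, it is equal or slightly shorter after cyclisation and longer before it.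

Key step: step 2

Catalyst: whichever antipode of the confined acid gives the (2S,4S) adduct is used; the sense of induction of this new reaction cannot be derived from precedent, and the choice is made by trial.

Remark: in adduct 8 the descriptors (2S,4S) correspond to the 2,4-cis isomer, and (2S) is the configuration required in the target, so the structures need no correction. The precursor pair 3 and 5 is kept as it is:
- the phenol of 3 must be free to close the ring;
- C8 is left unsubstituted because a prenyl group there would cyclise onto the phenol under the acid;
- ring B carries an acetate because a free phenol or an alkyl ether would make the styrene prone to cationic oligomerisation and would make C2–O1 easier to ionise again.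

## Route

Step 1
Reactants: 1 3,4,5-trimethoxyphenol
Product: 3 2-hydroxy-4,5,6-trimethoxybenzaldehyde, via aryl iminium chloride 2 (not isolated)
Conditions: POCl3, DMF, 0 °C to rt; then H2O
Reagents that add atoms: N,N-dimethylformamide (CN(C)C=O); water (O)
Why: Vilsmeier–Haack formylation; the two positions ortho to the hydroxyl are equivalent and the para position is blocked, so the chloroiminium ion can only give iminium 2, which water hydrolyses to the salicylaldehyde 3.

Step 2
Reactants: 3 2-hydroxy-4,5,6-trimethoxybenzaldehyde; 4 trimethyl orthoformate; 5 4-acetoxystyrene (4-ethenylphenyl acetate)
Product: 8 (2S,4S)-4'-acetoxy-4,5,6,7-tetramethoxyflavan (2,4-cis), via dimethyl acetal 6 (not isolated), via O-methyl ortho-quinone methide cation 7 (not isolated)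
Conditions: IDPi acid (confined N-triflyl imidodiphosphorimidate built on two 3,3'-diaryl-BINOL units of like configuration, 5 mol%, the antipode that gives (2S,4S)-8), 4 (1.5 equiv), 5 (2 equiv), CH2Cl2, −40 °C; then Et3N
Reagents that add atoms: none
Why: Proposed new method: the acid catalyses acetalisation of 3 by 4 to 6 and then ionises 6 to the O-methyl ortho-quinone methide cation 7, held as a contact ion pair by the chiral imidodiphosphorimidate anion, which can also accept a hydrogen bond from the phenolic OH. The CH2 terminus of styrene 5 (future C3) adds to the cationic carbon (future C4) and the phenolic oxygen collapses onto the developing 4-acetoxybenzylic cation (future C2); this is an asynchronous inverse-demand [4+2] annulation in which C3–C4 forms first and the six-membered ring C closes by O1–C2 capture of the benzylic cation. The closest known reaction types are the achiral acid-promoted condensation of salicylaldehydes, orthoformates and styrenes to 2,4-cis-4-alkoxy-2-arylchromans and the chiral phosphoric acid-catalysed cycloadditions of ortho-quinone methides with styrenes; the new element is making the orthoformate variant enantioselective with a confined acid. The C2 configuration is controlled by the chiral counter-anion, which must shield one face of the heterodiene so that the styrene approaches from the other. The C4 configuration follows from C2 through the endo-like arrangement that places aryl and methoxy cis and pseudo-equatorial, and it is erased in step 4. Regiochemistry is secured by polarity: the nucleophilic styrene terminus meets the only electrophilic carbon and the cation that results is benzylic. The step also needs chemoselectivity for styrene capture over Friedel–Crafts attack by the electron-rich arenes and over oligomerisation of 5; the low temperature, the excess of 5, the moderate donor strength of the acetoxy group and the narrow catalyst pocket are relied on for this.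

Step 3
Reactants: 8 (2S,4S)-4'-acetoxy-4,5,6,7-tetramethoxyflavan
Product: 9 (2S)-4'-acetoxy-5,6,7-trimethoxyflavan-4-ol (mixture of C4 epimers)
Conditions: 0.5 M aq. HCl, THF, rt
Reagents that add atoms: water (O)
Why: Acid-catalysed SN1 hydrolysis of a benzylic methyl ether; the C4 cation is stabilised by O1 and the 5- and 7-methoxy groups, so dilute acid should suffice and the aryl acetate and C2 are not touched. The C4 epimer mixture is irrelevant because C4 is oxidised next.

Step 4
Reactants: 9 (2S)-4'-acetoxy-5,6,7-trimethoxyflavan-4-ol
Product: 10 (2S)-4'-acetoxy-5,6,7-trimethoxyflavanone
Conditions: Dess–Martin periodinane, pyridine, CH2Cl2, 0 °C to rt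
Reagents that add atoms: none
Why: Dess–Martin oxidation of a secondary benzylic alcohol under buffered, non-basic conditions; both C4 epimers converge on the ketone and C2, now α to an enolisable position, is not exposed to base.

Step 5
Reactants: 10 (2S)-4'-acetoxy-5,6,7-trimethoxyflavanone
Product: 12 (2S)-4'-acetoxy-5-hydroxy-6,7-dimethoxyflavanone, via dichloroboron aryloxide chelate 11 (not isolated)
Conditions: BCl3 (1.2 equiv), CH2Cl2, −78 to −20 °C; then H2O
Reagents that add atoms: none
Why: Chelation-directed peri-demethylation; BCl3 binds the C4 carbonyl and the 5-methoxy oxygen in a six-membered chelate, chloride removes that methyl group as chloromethane, and water frees the phenol from 11. The 6- and 7-methyl ethers and the aryl acetate lack this activation, and the low temperature and near-stoichiometric reagent limit a second demethylation at O6.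

Step 6
Reactants: 12 (2S)-4'-acetoxy-5-hydroxy-6,7-dimethoxyflavanone; 13 prenol (3-methylbut-2-en-1-ol)
Product: 14 (2S)-4'-acetoxy-6,7-dimethoxy-5-(3-methylbut-2-enyloxy)flavanone
Conditions: PPh3, DIAD, THF, 0 °C to rt
Reagents that add atoms: none
Why: Mitsunobu etherification; the chelated phenol is acidic enough to protonate the betaine and attacks the primary carbon of the activated prenol in an SN2 reaction. The medium is close to neutral, so C3 is not enolised, and the acetate keeps the 4'-oxygen out of the reaction.

Step 7
Reactants: 14 (2S)-4'-acetoxy-6,7-dimethoxy-5-(3-methylbut-2-enyloxy)flavanone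
Product: 17 (2S)-4'-acetoxy-5-hydroxy-6,7-dimethoxy-8-(3-methylbut-2-enyl)flavanone, via ortho-dienone 15 (not isolated), via para-dienone 16 (not isolated)
Conditions: Eu(fod)3 (10 mol%), CHCl3, 60 °C
Reagents that add atoms: none
Why: Para-Claisen–Cope rearrangement, as used for 5-O-prenyl flavanones; the trivalent europium chelate Eu(fod)3 (fod = 6,6,7,7,8,8,8-heptafluoro-2,2-dimethyloctane-3,5-dionate) binds the C4 carbonyl and O5 and accelerates the [3,3] shift to the blocked ortho carbon (15, drawn at C6; the C4a isomer funnels the same way). Dienone 15 cannot enolise, so a Cope shift carries the group to C8 (16) with restoration of the normal prenyl connectivity, and tautomerisation gives the phenol 17. C8 is the only position that can rearomatise, which fixes the regiochemistry.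

Step 8
Reactants: 17 (2S)-4'-acetoxy-5-hydroxy-6,7-dimethoxy-8-(3-methylbut-2-enyl)flavanone
Product: 18 (2S)-4',5-dihydroxy-6,7-dimethoxy-8-(3-methylbut-2-enyl)flavanone (the target)
Conditions: NH4OAc, MeOH–H2O (4:1), rt
Reagents that add atoms: none
Why: Near-neutral solvolysis (transesterification) of an aryl acetate catalysed by ammonium acetate; no phenoxide or C3 enolate builds up, so ring C should not open and C2 should stay (S). The prenyl group has no free ortho phenol and is not exposed to acid.

## Compound list

1 | 3,4,5-trimethoxyphenol | COc1cc(O)cc(OC)c1OC | starting material
2 | N-[(2-hydroxy-4,5,6-trimethoxyphenyl)methylidene]-N-methylmethanaminium chloride | C[N+](C)=Cc1c(O)cc(OC)c(OC)c1OC.[Cl-] | intermediate (not isolated)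
3 | 2-hydroxy-4,5,6-trimethoxybenzaldehyde | COc1cc(O)c(C=O)c(OC)c1OC | intermediate
4 | trimethyl orthoformate | COC(OC)OC | starting material
5 | 4-acetoxystyrene (4-ethenylphenyl acetate) | C=Cc1ccc(OC(C)=O)cc1 | starting material
6 | 2-(dimethoxymethyl)-3,4,5-trimethoxyphenol | COC(OC)c1c(O)cc(OC)c(OC)c1OC | intermediate (not isolated)
7 | (2-hydroxy-4,5,6-trimethoxyphenyl)(methoxy)methylium, the O-methyl ortho-quinone methide cation, paired with the catalyst anion | C[O+]=Cc1c(O)cc(OC)c(OC)c1OC | intermediate (not isolated)
8 | 4-[(2S,4S)-4,5,6,7-tetramethoxy-3,4-dihydro-2H-chromen-2-yl]phenyl acetate (2,4-cis) | COc1c(OC)c2c(cc1OC)O[C@H](c1ccc(OC(C)=O)cc1)C[C@@H]2OC | intermediate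
9 | 4-[(2S)-4-hydroxy-5,6,7-trimethoxy-3,4-dihydro-2H-chromen-2-yl]phenyl acetate (C4 epimers) | COc1c(OC)c2c(cc1OC)O[C@H](c1ccc(OC(C)=O)cc1)CC2O | intermediate
10 | 4-[(2S)-5,6,7-trimethoxy-4-oxo-3,4-dihydro-2H-chromen-2-yl]phenyl acetate | COc1c(OC)c2c(cc1OC)O[C@H](c1ccc(OC(C)=O)cc1)CC2=O | intermediate
11 | 4-[(2S)-5-(dichloroboranyloxy)-6,7-dimethoxy-4-oxo-3,4-dihydro-2H-chromen-2-yl]phenyl acetate (boron chelated to the C4 carbonyl) | COc1c(OB(Cl)Cl)c2c(cc1OC)O[C@H](c1ccc(OC(C)=O)cc1)CC2=O | intermediate (not isolated)
12 | 4-[(2S)-5-hydroxy-6,7-dimethoxy-4-oxo-3,4-dihydro-2H-chromen-2-yl]phenyl acetate | COc1c(O)c2c(cc1OC)O[C@H](c1ccc(OC(C)=O)cc1)CC2=O | intermediate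
13 | prenol (3-methylbut-2-en-1-ol) | CC(C)=CCO | starting material
14 | 4-[(2S)-6,7-dimethoxy-5-(3-methylbut-2-enyloxy)-4-oxo-3,4-dihydro-2H-chromen-2-yl]phenyl acetate | COc1c(OCC=C(C)C)c2c(cc1OC)O[C@H](c1ccc(OC(C)=O)cc1)CC2=O | intermediate
15 | 4-[(2S)-6,7-dimethoxy-6-(2-methylbut-3-en-2-yl)-4,5-dioxo-3,4,5,6-tetrahydro-2H-chromen-2-yl]phenyl acetate (ortho-dienone, C6 epimers) | O1[C@H](c3ccc(OC(C)=O)cc3)CC(=O)C2=C1C=C(OC)C(OC)(C(C)(C)C=C)C2=O | intermediate (not isolated)
16 | 4-[(2S)-6,7-dimethoxy-8-(3-methylbut-2-enyl)-4,5-dioxo-3,4,5,8-tetrahydro-2H-chromen-2-yl]phenyl acetate (para-dienone, C8 epimers) | O1[C@H](c3ccc(OC(C)=O)cc3)CC(=O)C2=C1C(CC=C(C)C)C(OC)=C(OC)C2=O | intermediate (not isolated)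
17 | 4-[(2S)-5-hydroxy-6,7-dimethoxy-8-(3-methylbut-2-enyl)-4-oxo-3,4-dihydro-2H-chromen-2-yl]phenyl acetate | COc1c(O)c2c(c(CC=C(C)C)c1OC)O[C@H](c1ccc(OC(C)=O)cc1)CC2=O | intermediate
18 | (2S)-5-hydroxy-2-(4-hydroxyphenyl)-6,7-dimethoxy-8-(3-methylbut-2-enyl)-2,3-dihydro-4H-chromen-4-one | COc1c(O)c2c(c(CC=C(C)C)c1OC)O[C@H](c1ccc(O)cc1)CC2=O | target

## Step count and uncertain steps

Total step count: 8. Longest linear sequence: 8 steps, from 1 to 18; 4, 5 and 13 are bought.

Step 2 (key step, proposed new method). The most likely failure is poor enantioface discrimination: the ion pair of 7 is loose, and any reaction outside the catalyst pocket or catalysed by trace achiral acid gives racemic adduct. Oligomerisation of 5 and re-ionisation of the 4-methoxy group of the adduct, followed by a second styrene addition, can also take material. The fallback uses known chemistry and sets out from 1: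
- Friedel–Crafts acetylation (AcOH, BF3·OEt2, 90 °C) should give 1-(2-hydroxy-4,5,6-trimethoxyphenyl)ethanone F1.
- Condensation with N,N-dimethylformamide dimethyl acetal (COC(OC)N(C)C) should give the enaminone (E)-3-(dimethylamino)-1-(2-hydroxy-4,5,6-trimethoxyphenyl)prop-2-en-1-one F2.
- HCl in CH2Cl2 should close it to 5,6,7-trimethoxychromone F3.
- Asymmetric conjugate addition of (4-acetoxyphenyl)boronic acid (CC(=O)Oc1ccc(B(O)O)cc1) under divalent palladium catalysis (Pd(OCOCF3)2, the antipode of the tert-butyl pyridine-oxazoline ligand that delivers the (2S) product, NH4PF6, H2O, 1,2-dichloroethane, 60 °C) should then give the flavanone.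

The fallback comes back to the route at 10.

Step 7. The most likely failure is heterolytic loss of the prenyl group from the Lewis-acid-bound ether, returning the phenol, in competition with the two sigmatropic shifts; the 6-methoxy group makes the first shift more crowded than in the known 6-unsubstituted cases. The fallback sets out from 12 and also bypasses step 6:
- Iodination with N-iodosuccinimide in DMF at C8, the only free and strongly activated ring A position, should give (2S)-4'-acetoxy-5-hydroxy-8-iodo-6,7-dimethoxyflavanone F4.
- Stille coupling with tributyl(3-methylbut-2-enyl)stannane (CCCC[Sn](CCCC)(CCCC)CC=C(C)C) and the zerovalent palladium complex Pd(PPh3)4 in DMF at 90 °C should attach the linear prenyl group.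

The fallback comes back to the route at 17.

Step 3. The most likely failure is diversion of the C4 cation: loss of a C3 proton to the flav-3-ene, or capture by C8 of a second molecule, in competition with capture by water; slow hydrolysis of the acetate is a lesser concern. The fallback sets out from 8 and changes the reaction type from solvolysis to oxidation. DDQ in wet CH2Cl2 at 0 °C should abstract the C4 hydride of the electron-rich benzylic methyl ether, as in the oxidative removal of p-methoxybenzyl ethers, and the resulting methoxy-oxocarbenium ion should be hydrolysed to the ketone. It comes back to the route at 10 and makes no new compound (F0).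

Step 8. The most likely failure is erosion of the C2 configuration by reversible opening of ring C, which becomes easier once the 4'-phenol is free, since its phenoxide can expel O1. The fallback sets out from 17 and replaces solvolysis by biocatalysis: immobilised Candida antarctica lipase B with n-butanol in tert-butyl methyl ether at 40 °C should transfer the acetyl group to butanol at neutral pH. It comes back to the route at 18 and makes no new compound (F0).

## Further compounds

F1 | step 2 | 1-(2-hydroxy-4,5,6-trimethoxyphenyl)ethanone | CC(=O)c1c(O)cc(OC)c(OC)c1OC
F2 | step 2 | (E)-3-(dimethylamino)-1-(2-hydroxy-4,5,6-trimethoxyphenyl)prop-2-en-1-one | CN(C)/C=C/C(=O)c1c(O)cc(OC)c(OC)c1OC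
F3 | step 2 | 5,6,7-trimethoxychromone (5,6,7-trimethoxy-4H-chromen-4-one) | COc1cc2occc(=O)c2c(OC)c1OC
F4 | step 7 | (2S)-4'-acetoxy-5-hydroxy-8-iodo-6,7-dimethoxyflavanone | COc1c(O)c2c(c(I)c1OC)O[C@H](c1ccc(OC(C)=O)cc1)CC2=O
F0 | step 3 | none | none
F0 | step 8 | none | none
A1 | alternative 1 | (2S)-4-(tert-butyldimethylsilyloxy)-2-[4-(tert-butyldimethylsilyloxy)phenyl]-5,6,7-trimethoxy-8-prenyl-2H-chromene | COc1c(OC)c2c(c(CC=C(C)C)c1OC)O[C@H](c1ccc(O[Si](C)(C)C(C)(C)C)cc1)C=C2O[Si](C)(C)C(C)(C)C
A2 | alternative 1 | (S)-1-[4-(tert-butyldimethylsilyloxy)phenyl]allyl 2-[1-(tert-butyldimethylsilyloxy)vinyl]-3,4,5-trimethoxy-6-prenylphenyl ether | C=C(O[Si](C)(C)C(C)(C)C)c1c(OC)c(OC)c(OC)c(CC=C(C)C)c1O[C@@H](C=C)c1ccc(O[Si](C)(C)C(C)(C)C)cc1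
A3 | alternative 2 | (2S)-4'-acetoxy-5,6-dihydroxy-7-methoxy-8-prenylflavanone | Oc1c(O)c2c(c(CC=C(C)C)c1OC)O[C@H](c1ccc(OC(C)=O)cc1)CC2=O
A4 | alternative 2 | (S)-3-(4-acetoxyphenyl)-1-[2,3-dihydroxy-4-methoxy-5-(3-methylbut-2-enyl)phenyl]-3-hydroxypropan-1-one | COc1c(O)c(O)c(C(=O)C[C@H](O)c2ccc(OC(C)=O)cc2)cc1CC=C(C)C
A5 | alternative 3 | (2S)-4'-acetoxy-5,6,7-trimethoxy-8-prenylflavanone | COc1c(OC)c2c(c(CC=C(C)C)c1OC)O[C@H](c1ccc(OC(C)=O)cc1)CC2=O
A6 | alternative 3 | (3S)-3-(4-acetoxyphenyl)-3-[3,4,5-trimethoxy-2-(3-methylbut-2-enyl)phenoxy]propanoic acid | COc1cc(O[C@H](c2ccc(OC(C)=O)cc2)CC(=O)O)c(CC=C(C)C)c(OC)c1OC
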